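**Retrosynthetic overview**
- The target comes from a fully protected isocoumarin (two phenolic MOM ethers, one TBS ether); its pyranone ring is the last ring formed, by enol-lactonisation of a methyl 2-(2-oxo-dienyl)benzoate.
- Key disconnection: the ArCH2–C(=O) bond, made by an intermolecular Claisen-type condensation of the ester-stabilised benzylic anion of a protected 5-chloro-orsellinate with a (2E,4E)-dienyl Weinreb amide that already carries the complete tetrahydrofuran.
- The dienamide comes from an enal by Horner–Wadsworth–Emmons olefination; the enal comes from a 2-vinyltetrahydrofuran by cross-metathesis.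
- The tetrahydrofuran is the first ring formed: acid-catalysed opening of a trans-vinyl epoxide by the C5 hydroxyl (inversion at C2), the epoxide coming from Sharpless epoxidation of an (E)-allylic alcohol built from methyl (R)-3-hydroxybutanoate.
- The benzene ring is bought as methyl orsellinate (chlorination, MOM protection). Ring order: tetrahydrofuran, then pyranone.

Assumption: the target is the (2R,3S,5R),(1E,3E) isomer written in the SMILES; TBS = tert-butyldimethylsilyl, MOM = methoxymethyl, SEM = 2-(trimethylsilyl)ethoxymethyl; C2, C3 and C5 refer to tetrahydrofuran numbering.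

**Route**

Step 1
Reactants: 1 methyl (R)-3-hydroxybutanoate
Product: 2 methyl (R)-3-(TBS-oxy)butanoate
Conditions: TBSCl, imidazole, DMF, rt
Reagents that add atoms: tert-butyldimethylsilyl chloride, CC(C)(C)[Si](C)(C)Cl
Why: Routine silyl ether formation masks the hydroxyl; the chiral-pool (R) centre is untouched and becomes C5.

Step 2
Reactants: 2 methyl (R)-3-(TBS-oxy)butanoate
Product: 3 (R)-3-(TBS-oxy)butanal
Conditions: iBu2AlH (1.05 equiv), CH2Cl2, −78 °C
Reagents that add atoms: none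
Why: Low-temperature partial hydride reduction of an ester to the aldehyde is dependable for β-silyloxy esters and leaves the stereocentre alone.

Step 3
Reactants: 3 (R)-3-(TBS-oxy)butanal
Product: 4 ethyl (R,E)-5-(TBS-oxy)hex-2-enoate
Conditions: Ph3P=CHCO2Et, CH2Cl2, rt
Reagents that add atoms: (carbethoxymethylene)triphenylphosphorane, CCOC(=O)C=P(c1ccccc1)(c1ccccc1)c1ccccc1
Why: Wittig olefination with a stabilised ylide gives the (E)-enoate selectively.

Step 4
Reactants: 4 ethyl (R,E)-5-(TBS-oxy)hex-2-enoate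
Product: 5 (R,E)-5-(TBS-oxy)hex-2-en-1-ol
Conditions: iBu2AlH (2.3 equiv), CH2Cl2, −78 → 0 °C
Reagents that add atoms: none
Why: 1,2-Reduction of the enoate by the aluminium hydride gives the (E)-allylic alcohol needed for directed epoxidation.

Step 5
Reactants: 5 (R,E)-5-(TBS-oxy)hex-2-en-1-ol
Product: 6 [(2S,3S)-3-[(R)-2-(TBS-oxy)propyl]oxiran-2-yl]methanol
Conditions: Ti(OiPr)4 (10 mol%), L-(+)-diisopropyl tartrate (12 mol%), t-BuOOH, 4 Å MS, CH2Cl2, −20 °C
Reagents that add atoms: tert-butyl hydroperoxide, CC(C)(C)OO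
Why: Sharpless asymmetric epoxidation: the L-(+)-tartrate titanium catalyst delivers oxygen to one face of the (E)-allylic alcohol under reagent control, setting both epoxide carbons (the future C2 and C3) as (2S,3S) regardless of the remote silyloxy centre.

Step 6
Reactants: 6 [(2S,3S)-3-[(R)-2-(TBS-oxy)propyl]oxiran-2-yl]methanol
Product: 7 (2R,3S)-3-[(R)-2-(TBS-oxy)propyl]oxirane-2-carbaldehyde
Conditions: Dess–Martin periodinane, pyridine, CH2Cl2, 0 °C → rt
Reagents that add atoms: none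
Why: Buffered Dess–Martin oxidation gives the epoxy aldehyde without epimerisation (the descriptor changes only because of CIP priorities).

Step 7
Reactants: 7 (2R,3S)-3-[(R)-2-(TBS-oxy)propyl]oxirane-2-carbaldehyde
Product: 8 (2S,3S)-2-[(R)-2-(TBS-oxy)propyl]-3-vinyloxirane
Conditions: Ph3PCH3Br, KN(SiMe3)2, THF, 0 °C; then 7, −78 → 0 °C
Reagents that add atoms: methyltriphenylphosphonium bromide, C[P+](c1ccccc1)(c1ccccc1)c1ccccc1.[Br-]
Why: Wittig methylenation converts the aldehyde into the vinyl group that activates the adjacent epoxide carbon for the ring closure.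

Step 8
Reactants: 8 (2S,3S)-2-[(R)-2-(TBS-oxy)propyl]-3-vinyloxirane
Product: 9 (R)-1-[(2S,3S)-3-vinyloxiran-2-yl]propan-2-ol
Conditions: Bu4NF, THF, 0 °C → rt (volatile, not concentrated to dryness)
Reagents that add atoms: none
Why: Fluoride desilylation frees the C5 hydroxyl without touching the vinyl epoxide.

Step 9
Reactants: 9 (R)-1-[(2S,3S)-3-vinyloxiran-2-yl]propan-2-ol
Product: 10 (2R,3S,5R)-5-methyl-2-vinyltetrahydrofuran-3-ol
Conditions: camphor-10-sulfonic acid (10 mol%), CH2Cl2, 0 °C → rt (solution carried on)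
Reagents that add atoms: none
Why: Acid-catalysed intramolecular hydroxy-epoxide opening in the vinyl-activated endo mode (5-endo, the only alternative being a strained oxetane): the C5 hydroxyl attacks the allylic epoxide carbon with SN2 inversion, so the trans-epoxide gives the 2,3-trans ring with C2 (R), while C3 (S) and C5 (R) are retained.

Step 10
Reactants: 10 (2R,3S,5R)-5-methyl-2-vinyltetrahydrofuran-3-ol
Product: 11 (2R,3S,5R)-3-(TBS-oxy)-5-methyl-2-vinyltetrahydrofuran
Conditions: TBSCl, imidazole, DMF/CH2Cl2, rt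
Reagents that add atoms: tert-butyldimethylsilyl chloride, CC(C)(C)[Si](C)(C)Cl
Why: Silyl ether formation protects the ring hydroxyl against the strong bases used later.

Step 11
Reactants: 11 (2R,3S,5R)-3-(TBS-oxy)-5-methyl-2-vinyltetrahydrofuran
Product: 12 (E)-3-[(2R,3S,5R)-3-(TBS-oxy)-5-methyltetrahydrofuran-2-yl]prop-2-enal
Conditions: crotonaldehyde (5 equiv), second-generation Hoveyda–Grubbs catalyst RuCl2(=CH–C6H4-2-OiPr)(H2IMes) (5 mol%), CH2Cl2, 40 °C
Reagents that add atoms: (E)-but-2-enal (crotonaldehyde), C/C=C/C=O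
Why: Olefin cross-metathesis of the terminal vinyl group with an excess of the electron-poor partner gives the (E)-enal under thermodynamic control, with loss of propene.

Step 12
Reactants: 12 (E)-3-[(2R,3S,5R)-3-(TBS-oxy)-5-methyltetrahydrofuran-2-yl]prop-2-enal
Product: 13 (2E,4E)-N-methoxy-N-methyl-5-[(2R,3S,5R)-3-(TBS-oxy)-5-methyltetrahydrofuran-2-yl]penta-2,4-dienamide
Conditions: (EtO)2P(O)CH2C(O)N(OMe)Me, NaH, THF, 0 °C; then 12, 0 °C → rt
Reagents that add atoms: diethyl [2-(methoxy(methyl)amino)-2-oxoethyl]phosphonate, CCOP(=O)(CC(=O)N(C)OC)OCC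
Why: Horner–Wadsworth–Emmons olefination of the enal with the stabilised phosphonate anion gives the (2E,4E)-dienamide with high E selectivity.

Step 13
Reactants: 14 methyl 2,4-dihydroxy-6-methylbenzoate (methyl orsellinate)
Product: 15 methyl 3-chloro-4,6-dihydroxy-2-methylbenzoate
Conditions: SO2Cl2 (1.05 equiv), Et2O, 0 °C → rt; recrystallise
Reagents that add atoms: sulfuryl chloride, O=S(=O)(Cl)Cl
Why: Electrophilic aromatic chlorination of the doubly activated ring goes to the position next to the methyl group (para to the hydrogen-bonded hydroxyl, ortho to the free one), the expected preference for orsellinate-type rings; minor isomers are removed by crystallisation.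

Step 14
Reactants: 15 methyl 3-chloro-4,6-dihydroxy-2-methylbenzoate
Product: 16 methyl 3-chloro-4,6-bis(methoxymethoxy)-2-methylbenzoate
Conditions: NaH (2.5 equiv), MOMCl (2.5 equiv), DMF, 0 °C → rt
Reagents that add atoms: chloromethyl methyl ether, COCCl
Why: Williamson-type O-alkylation of both phenoxides gives base-stable acetal ethers that tolerate lateral lithiation.

Step 15
Reactants: 16 methyl 3-chloro-4,6-bis(methoxymethoxy)-2-methylbenzoate; 13 (2E,4E)-N-methoxy-N-methyl-5-[(2R,3S,5R)-3-(TBS-oxy)-5-methyltetrahydrofuran-2-yl]penta-2,4-dienamide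
Product: 19 methyl 3-chloro-4,6-bis(methoxymethoxy)-2-[(3E,5E)-2-oxo-6-[(2R,3S,5R)-3-(TBS-oxy)-5-methyltetrahydrofuran-2-yl]hexa-3,5-dien-1-yl]benzoate, via lithiated toluate 17 (not isolated), via tetrahedral lithium adduct 18 (not isolated)
Conditions: 16 (1.2 equiv), LiN(iPr)2 (2.4 equiv), THF, −78 °C, 10 min; then 13 (1.0 equiv), −78 °C, 15 min; AcOH quench at −78 °C
Reagents that add atoms: none
Why: Crossed Claisen-type condensation: the ester-stabilised benzylic (vinylogous enolate) anion from lateral lithiation attacks the Weinreb amide carbonyl in a 1,2-sense at −78 °C with short contact time, and the chelated adduct 18 releases the ketone only on quench, so there is no over-addition and no stereocentre is touched.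

Step 16
Reactants: 19 methyl 3-chloro-4,6-bis(methoxymethoxy)-2-[(3E,5E)-2-oxo-6-[(2R,3S,5R)-3-(TBS-oxy)-5-methyltetrahydrofuran-2-yl]hexa-3,5-dien-1-yl]benzoate
Product: 20 5-chloro-6,8-bis(methoxymethoxy)-3-[(1E,3E)-4-[(2R,3S,5R)-3-(TBS-oxy)-5-methyltetrahydrofuran-2-yl]buta-1,3-dien-1-yl]-1H-isochromen-1-one
Conditions: DBU (1.5 equiv), 4 Å MS, PhMe, 60 °C
Reagents that add atoms: none
Why: Base-mediated enol lactonisation (intramolecular O-acylation of the benzylic ketone enolate by the ortho ester) closes the pyranone and is driven by loss of methanol and the fully conjugated isocoumarin.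

Step 17
Reactants: 20 5-chloro-6,8-bis(methoxymethoxy)-3-[(1E,3E)-4-[(2R,3S,5R)-3-(TBS-oxy)-5-methyltetrahydrofuran-2-yl]buta-1,3-dien-1-yl]-1H-isochromen-1-one
Product: 21 5-chloro-3-[(1E,3E)-4-[(2R,3S,5R)-3-hydroxy-5-methyltetrahydrofuran-2-yl]buta-1,3-dien-1-yl]-6,8-bis(methoxymethoxy)-1H-isochromen-1-one
Conditions: Bu4NF, AcOH, THF, 0 °C → rt
Reagents that add atoms: none
Why: Buffered fluoride desilylation removes the TBS ether without opening the lactone.

Step 18
Reactants: 21 5-chloro-3-[(1E,3E)-4-[(2R,3S,5R)-3-hydroxy-5-methyltetrahydrofuran-2-yl]buta-1,3-dien-1-yl]-6,8-bis(methoxymethoxy)-1H-isochromen-1-one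
Product: 22 5-chloro-6,8-dihydroxy-3-[(1E,3E)-4-[(2R,3S,5R)-3-hydroxy-5-methyltetrahydrofuran-2-yl]buta-1,3-dien-1-yl]-1H-isochromen-1-one
Conditions: HCl (1.25 M in MeOH), THF, 0 °C → rt, monitored closely
Reagents that add atoms: none
Why: Acid-catalysed acetal exchange with methanol cleaves both phenolic MOM ethers (the peri one fastest), ideally before the allylic ring ether or the diene is affected, and gives the target with all three stereocentres unchanged.

**Compound list**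
1 | methyl (R)-3-hydroxybutanoate | C[C@@H](O)CC(=O)OC | starting material
2 | methyl (R)-3-(TBS-oxy)butanoate | C[C@@H](O[Si](C)(C)C(C)(C)C)CC(=O)OC | intermediate
3 | (R)-3-(TBS-oxy)butanal | C[C@@H](O[Si](C)(C)C(C)(C)C)CC=O | intermediate
4 | ethyl (R,E)-5-(TBS-oxy)hex-2-enoate | C[C@@H](O[Si](C)(C)C(C)(C)C)C/C=C/C(=O)OCC | intermediate
5 | (R,E)-5-(TBS-oxy)hex-2-en-1-ol | C[C@@H](O[Si](C)(C)C(C)(C)C)C/C=C/CO | intermediate
6 | [(2S,3S)-3-[(R)-2-(TBS-oxy)propyl]oxiran-2-yl]methanol | C[C@@H](O[Si](C)(C)C(C)(C)C)C[C@@H]1O[C@H]1CO | intermediate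
7 | (2R,3S)-3-[(R)-2-(TBS-oxy)propyl]oxirane-2-carbaldehyde | C[C@@H](O[Si](C)(C)C(C)(C)C)C[C@@H]1O[C@H]1C=O | intermediate
8 | (2S,3S)-2-[(R)-2-(TBS-oxy)propyl]-3-vinyloxirane | C[C@@H](O[Si](C)(C)C(C)(C)C)C[C@@H]1O[C@H]1C=C | intermediate
9 | (R)-1-[(2S,3S)-3-vinyloxiran-2-yl]propan-2-ol | C[C@@H](O)C[C@@H]1O[C@H]1C=C | intermediate
10 | (2R,3S,5R)-5-methyl-2-vinyltetrahydrofuran-3-ol | C[C@@H]1C[C@H](O)[C@@H](C=C)O1 | intermediate
11 | (2R,3S,5R)-3-(TBS-oxy)-5-methyl-2-vinyltetrahydrofuran | C[C@@H]1C[C@H](O[Si](C)(C)C(C)(C)C)[C@@H](C=C)O1 | intermediate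
12 | (E)-3-[(2R,3S,5R)-3-(TBS-oxy)-5-methyltetrahydrofuran-2-yl]prop-2-enal | C[C@@H]1C[C@H](O[Si](C)(C)C(C)(C)C)[C@@H](/C=C/C=O)O1 | intermediate
13 | (2E,4E)-N-methoxy-N-methyl-5-[(2R,3S,5R)-3-(TBS-oxy)-5-methyltetrahydrofuran-2-yl]penta-2,4-dienamide | C[C@@H]1C[C@H](O[Si](C)(C)C(C)(C)C)[C@@H](/C=C/C=C/C(=O)N(C)OC)O1 | intermediate
14 | methyl 2,4-dihydroxy-6-methylbenzoate (methyl orsellinate) | COC(=O)c1c(C)cc(O)cc1O | starting material
15 | methyl 3-chloro-4,6-dihydroxy-2-methylbenzoate | COC(=O)c1c(C)c(Cl)c(O)cc1O | intermediate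
16 | methyl 3-chloro-4,6-bis(methoxymethoxy)-2-methylbenzoate | COCOc1cc(OCOC)c(C(=O)OC)c(C)c1Cl | intermediate
17 | lithiated toluate: methyl 3-chloro-2-(lithiomethyl)-4,6-bis(methoxymethoxy)benzoate | [Li]Cc1c(Cl)c(OCOC)cc(OCOC)c1C(=O)OC | intermediate
18 | tetrahedral lithium adduct: lithium alkoxide of the N-methoxy-N-methyl hemiaminal formed from 17 and 13 (new carbinol centre undefined) | C[C@@H]1C[C@H](O[Si](C)(C)C(C)(C)C)[C@@H](/C=C/C=C/C(O[Li])(Cc2c(Cl)c(OCOC)cc(OCOC)c2C(=O)OC)N(C)OC)O1 | intermediate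
19 | methyl 3-chloro-4,6-bis(methoxymethoxy)-2-[(3E,5E)-2-oxo-6-[(2R,3S,5R)-3-(TBS-oxy)-5-methyltetrahydrofuran-2-yl]hexa-3,5-dien-1-yl]benzoate | C[C@@H]1C[C@H](O[Si](C)(C)C(C)(C)C)[C@@H](/C=C/C=C/C(=O)Cc2c(Cl)c(OCOC)cc(OCOC)c2C(=O)OC)O1 | intermediate
20 | 5-chloro-6,8-bis(methoxymethoxy)-3-[(1E,3E)-4-[(2R,3S,5R)-3-(TBS-oxy)-5-methyltetrahydrofuran-2-yl]buta-1,3-dien-1-yl]-1H-isochromen-1-one | C[C@@H]1C[C@H](O[Si](C)(C)C(C)(C)C)[C@@H](/C=C/C=C/c2cc3c(Cl)c(OCOC)cc(OCOC)c3c(=O)o2)O1 | intermediate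
21 | 5-chloro-3-[(1E,3E)-4-[(2R,3S,5R)-3-hydroxy-5-methyltetrahydrofuran-2-yl]buta-1,3-dien-1-yl]-6,8-bis(methoxymethoxy)-1H-isochromen-1-one | C[C@@H]1C[C@H](O)[C@@H](/C=C/C=C/c2cc3c(Cl)c(OCOC)cc(OCOC)c3c(=O)o2)O1 | intermediate
22 | 5-chloro-6,8-dihydroxy-3-[(1E,3E)-4-[(2R,3S,5R)-3-hydroxy-5-methyltetrahydrofuran-2-yl]buta-1,3-dien-1-yl]-1H-isochromen-1-one | C[C@@H]1C[C@H](O)[C@@H](/C=C/C=C/c2cc3c(Cl)c(O)cc(O)c3c(=O)o2)O1 | target

**Step count and risks**

Total: 18 steps. Longest linear sequence: 16 steps (steps 1–12, then 15–18); the arene branch is steps 13–14.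

Steps most likely to fail:

Step 15 (Claisen-type fragment union). The soft benzylic anion may add to dienamide 13 in a conjugate (1,4 or 1,6) sense instead of at the carbonyl. Fallback: replace the acyl donor by an aldehyde and oxidise afterwards. Setting out from 13, reduction with iBu2AlH (THF, −78 °C) gives (2E,4E)-5-[(2R,3S,5R)-3-(TBS-oxy)-5-methyltetrahydrofuran-2-yl]penta-2,4-dienal F2. Lithiated toluate 17 (from 16) adds to it 1,2 at −78 °C in a vinylogous aldol addition, with a cold AcOH quench before the alkoxide can lactonise. This gives methyl 3-chloro-2-[(3E,5E)-2-hydroxy-6-[(2R,3S,5R)-3-(TBS-oxy)-5-methyltetrahydrofuran-2-yl]hexa-3,5-dien-1-yl]-4,6-bis(methoxymethoxy)benzoate F3 (carbinol epimers, of no consequence). Dess–Martin oxidation (pyridine, CH2Cl2) comes back to the route at keto ester 19.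

Step 11 (cross-metathesis). The vinyl group sits on a ring carbon flanked by the ring oxygen and the bulky silyloxy carbon and may not turn over with an electron-poor partner. Fallback: setting out from 11, ozonolysis (O3, CH2Cl2, −78 °C; then PPh3) gives (2S,3S,5R)-3-(TBS-oxy)-5-methyltetrahydrofuran-2-carbaldehyde F1. Wittig homologation with (triphenylphosphoranylidene)acetaldehyde (PhMe, 80 °C) comes back to the route at enal 12.

Step 18 (MOM removal). Acid may ionise the dienyl-allylic ring ether or add methanol to the diene before both acetals are gone. Fallback: switch to fluoride-labile phenol protection. Setting out from 15, alkylation with SEMCl/NaH (DMF, 0 °C) gives methyl 3-chloro-2-methyl-4,6-bis{[2-(trimethylsilyl)ethoxy]methoxy}benzoate F4. The same LiN(iPr)2 condensation with 13 gives methyl 3-chloro-2-[(3E,5E)-2-oxo-6-[(2R,3S,5R)-3-(TBS-oxy)-5-methyltetrahydrofuran-2-yl]hexa-3,5-dien-1-yl]-4,6-bis{[2-(trimethylsilyl)ethoxy]methoxy}benzoate F5. The same DBU lactonisation gives 5-chloro-3-[(1E,3E)-4-[(2R,3S,5R)-3-(TBS-oxy)-5-methyltetrahydrofuran-2-yl]buta-1,3-dien-1-yl]-6,8-bis{[2-(trimethylsilyl)ethoxy]methoxy}-1H-isochromen-1-one F6. One fluoride step (Bu4NF, DMPU/THF, 45 °C) then removes both SEM ethers and the TBS ether and comes back to the route at target 22.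

**Further compounds**
F1 | step 11 | (2S,3S,5R)-3-(TBS-oxy)-5-methyltetrahydrofuran-2-carbaldehyde | C[C@@H]1C[C@H](O[Si](C)(C)C(C)(C)C)[C@@H](C=O)O1
F2 | step 15 | (2E,4E)-5-[(2R,3S,5R)-3-(TBS-oxy)-5-methyltetrahydrofuran-2-yl]penta-2,4-dienal | C[C@@H]1C[C@H](O[Si](C)(C)C(C)(C)C)[C@@H](/C=C/C=C/C=O)O1
F3 | step 15 | methyl 3-chloro-2-[(3E,5E)-2-hydroxy-6-[(2R,3S,5R)-3-(TBS-oxy)-5-methyltetrahydrofuran-2-yl]hexa-3,5-dien-1-yl]-4,6-bis(methoxymethoxy)benzoate | C[C@@H]1C[C@H](O[Si](C)(C)C(C)(C)C)[C@@H](/C=C/C=C/C(O)Cc2c(Cl)c(OCOC)cc(OCOC)c2C(=O)OC)O1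
F4 | step 18 | methyl 3-chloro-2-methyl-4,6-bis{[2-(trimethylsilyl)ethoxy]methoxy}benzoate | COC(=O)c1c(C)c(Cl)c(OCOCC[Si](C)(C)C)cc1OCOCC[Si](C)(C)C
F5 | step 18 | methyl 3-chloro-2-[(3E,5E)-2-oxo-6-[(2R,3S,5R)-3-(TBS-oxy)-5-methyltetrahydrofuran-2-yl]hexa-3,5-dien-1-yl]-4,6-bis{[2-(trimethylsilyl)ethoxy]methoxy}benzoate | C[C@@H]1C[C@H](O[Si](C)(C)C(C)(C)C)[C@@H](/C=C/C=C/C(=O)Cc2c(Cl)c(OCOCC[Si](C)(C)C)cc(OCOCC[Si](C)(C)C)c2C(=O)OC)O1
F6 | step 18 | 5-chloro-3-[(1E,3E)-4-[(2R,3S,5R)-3-(TBS-oxy)-5-methyltetrahydrofuran-2-yl]buta-1,3-dien-1-yl]-6,8-bis{[2-(trimethylsilyl)ethoxy]methoxy}-1H-isochromen-1-one | C[C@@H]1C[C@H](O[Si](C)(C)C(C)(C)C)[C@@H](/C=C/C=C/c2cc3c(Cl)c(OCOCC[Si](C)(C)C)cc(OCOCC[Si](C)(C)C)c3c(=O)o2)O1
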